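**Plan**
Labels: C1' is the ring carbon bearing the aroyl carbonyl, C2' the alkene CH, C3' and C4' the CH2 groups, C5' the CH(CH3), C6' the CH bearing the carbinol C1'' (methyl C2'').
Cuts: first the bond between the ketone carbon and C1' (aryl aldehyde plus cyclohexenyl triflate), then C5'–C6' and C2'–C3' in the carbocycle. On the coumarin the cuts are C6–prenyl (back to an O7 ether), C8–CHO, and the pyranone bonds C4–C4a and O1–C2.
Enabling feature: with C1' and C1'' both raised to the ketone level, C2'–C1'–C6'–C1''–C2'' is acetylacetone and C3'–C4'–C5' with its methyl is crotonaldehyde, so ring C1'–C6' is a [3+3] Michael/aldol product.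
Forward: step 1 closes the carbocycle, and steps 2–4 reduce and silylate the acetyl group and turn the enone into the C1' triflate. Steps 5–10 close the coumarin ring (Pechmann) and functionalise C8 and C6. Steps 11–13 join the halves by Ni/Cr coupling, oxidise and desilylate.
Stereochemistry: the target is (5'R,6'R,1''S) with the C5' methyl and the C6' side chain cis. C5' comes from the (S)-prolinol silyl ether catalyst in step 1, and C6' and C1'' together from a ketoreductase dynamic kinetic reduction in step 2. Neither centre is enolisable after step 4.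

Key step: step 1

Assumption: a Prelog-selective ketoreductase that accepts the (6S) keto epimer of diketone 5 is taken to be identifiable by screening a commercial enzyme panel, as is usual for dynamic reductions of alpha-substituted beta-dicarbonyl compounds.

**Step 1**
Reactants: 1 pentane-2,4-dione (acetylacetone); 2 (E)-but-2-enal (crotonaldehyde)
Product: 5 (5R)-6-acetyl-5-methylcyclohex-2-en-1-one, via keto aldehyde 3 (not isolated), via lactol 4 (not isolated)
Conditions: (S)-2-[diphenyl(trimethylsilyloxy)methyl]pyrrolidine (10 mol%), PhCO2H (10 mol%), toluene, 0 °C to rt; then p-TsOH·H2O (20 mol%), 80 °C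
Reagents that add atoms: none
Why: The (S)-pyrrolidine condenses with 2 to an E-iminium ion whose Si face at C3 is covered by the CPh2(OTMS) group, so the enol of 1 adds through its central carbon to the Re face (bond C6'–C5'), setting C5' as R, and hydrolysis of the enamine gives keto aldehyde 3, which rests as lactol 4. Acid reopens 4, the enol of one methyl ketone attacks the aldehyde (bond C2'–C3') and the aldol loses water to the conjugated enone. The closest known reaction is the prolinol silyl ether catalysed Michael addition of beta-keto esters to enals followed by acid-mediated aldol condensation to cyclohex-2-enones, and Michael additions of acetylacetone to enals under this catalysis are also known. The six-membered ring closes in a 6-(enolendo)-exo-trig aldol. The step needs 1,4- over 1,2-addition and a single Michael addition, which iminium activation and capture of the adduct as lactol 4 should secure, and it needs aldol closure to win over dehydration of 4 to a 4H-pyran, which the wet acid keeps reversible while enone formation is an irreversible exit. C6' stays enolisable and is left undefined here.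

**Step 2**
Reactants: 5 (5R)-6-acetyl-5-methylcyclohex-2-en-1-one
Product: 6 (5R,6S)-6-[(1S)-1-hydroxyethyl]-5-methylcyclohex-2-en-1-one
Conditions: NADPH-dependent ketoreductase (Prelog-selective), NADP+ (cat.), i-PrOH (10% v/v), phosphate buffer pH 7, 30 °C
Reagents that add atoms: none
Why: Biocatalytic dynamic kinetic reduction of an alpha-substituted beta-diketone, in which the C6 epimers of the keto form interconvert through the enol, the enzyme takes the (6S) epimer and delivers hydride to the Re face of the acetyl carbonyl, so that C6' and C1'' are set together while the conjugated ring carbonyl is left alone.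

**Step 3**
Reactants: 6 (5R,6S)-6-[(1S)-1-hydroxyethyl]-5-methylcyclohex-2-en-1-one
Product: 7 (5R,6S)-6-[(1S)-1-{[tert-butyl(dimethyl)silyl]oxy}ethyl]-5-methylcyclohex-2-en-1-one
Conditions: TBSOTf, 2,6-lutidine, CH2Cl2, −78 °C
Reagents that add atoms: tert-butyldimethylsilyl trifluoromethanesulfonate, CC(C)(C)[Si](C)(C)OS(=O)(=O)C(F)(F)F
Why: Silyl ether formation with a silyl triflate and a hindered base is fast at low temperature, where the alpha centre C6 of the beta-hydroxy ketone should neither epimerise nor undergo retro-aldol cleavage.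

**Step 4**
Reactants: 7 (5R,6S)-6-[(1S)-1-{[tert-butyl(dimethyl)silyl]oxy}ethyl]-5-methylcyclohex-2-en-1-one
Product: 9 (5R,6S)-6-[(1S)-1-{[tert-butyl(dimethyl)silyl]oxy}ethyl]-5-methylcyclohex-1-en-1-yl trifluoromethanesulfonate, via lithium enolate 8 (not isolated)
Conditions: Li[HB(s-Bu)3] (1.05 equiv), THF, −78 °C; then PhNTf2, −78 °C to 0 °C
Reagents that add atoms: N-phenylbis(trifluoromethanesulfonimide), O=S(=O)(N(c1ccccc1)S(=O)(=O)C(F)(F)F)C(F)(F)F
Why: Conjugate reduction of a beta-unsubstituted cyclohexenone by the hindered trialkylborohydride gives the C1–C2 enolate regiospecifically and O-triflation fixes the double bond between C1' and C2', while C6 is never deprotonated and keeps its configuration.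

**Step 5**
Reactants: 10 5-methoxybenzene-1,3-diol (5-methoxyresorcinol); 11 ethyl 2-methyl-3-oxobutanoate
Product: 12 7-hydroxy-5-methoxy-3,4-dimethyl-2H-chromen-2-one
Conditions: conc. H2SO4, 0 °C to rt
Reagents that add atoms: none
Why: Pechmann condensation, in which C–C bond formation at either of the two equivalent ring positions between OH and OMe followed by lactonisation leads to the 7-hydroxy-5-methoxy isomer, the 5-hydroxy-7-methoxy isomer from attack between the two hydroxyls being the expected by-product to be removed by crystallisation.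

**Step 6**
Reactants: 12 7-hydroxy-5-methoxy-3,4-dimethyl-2H-chromen-2-one
Product: 13 7-hydroxy-5-methoxy-3,4-dimethyl-2-oxo-2H-chromene-8-carbaldehyde
Conditions: hexamethylenetetramine, CF3CO2H, 80 °C; then H2O, 60 °C
Reagents that add atoms: hexamethylenetetramine, C1N2CN3CN1CN(C2)C3; water, O
Why: Duff formylation, in which the iminium ion from hexamethylenetetramine attacks C8, the position ortho to the 7-hydroxyl and para to the 5-methoxy group that is the usual site of substitution in 7-hydroxycoumarins, and hydrolysis on aqueous work-up releases the aldehyde.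

**Step 7**
Reactants: 13 7-hydroxy-5-methoxy-3,4-dimethyl-2-oxo-2H-chromene-8-carbaldehyde; 14 3-chloro-3-methylbut-1-yne
Product: 15 5-methoxy-3,4-dimethyl-7-[(2-methylbut-3-yn-2-yl)oxy]-2-oxo-2H-chromene-8-carbaldehyde
Conditions: DBU, CuCl2·2H2O (cat.), MeCN, 0 °C to rt
Reagents that add atoms: none
Why: Copper-catalysed O-alkylation of a phenol with a tertiary propargylic chloride is a standard route to aryl 1,1-dimethylpropargyl ethers and works well with acidic, electron-poor phenols such as this one.

**Step 8**
Reactants: 15 5-methoxy-3,4-dimethyl-7-[(2-methylbut-3-yn-2-yl)oxy]-2-oxo-2H-chromene-8-carbaldehyde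
Product: 16 5-methoxy-3,4-dimethyl-7-[(2-methylbut-3-en-2-yl)oxy]-2-oxo-2H-chromene-8-carbaldehyde
Conditions: H2 (1 atm), Pd/CaCO3 poisoned with Pb(OAc)2, quinoline, EtOAc, rt
Reagents that add atoms: none
Why: Lindlar semihydrogenation should stop at the terminal alkene and leave the aldehyde and the tetrasubstituted C3=C4 bond of the coumarin untouched.

**Step 9**
Reactants: 16 5-methoxy-3,4-dimethyl-7-[(2-methylbut-3-en-2-yl)oxy]-2-oxo-2H-chromene-8-carbaldehyde
Product: 17 7-hydroxy-5-methoxy-3,4-dimethyl-6-(3-methylbut-2-en-1-yl)-2-oxo-2H-chromene-8-carbaldehyde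
Conditions: toluene, 110 °C
Reagents that add atoms: none
Why: Aromatic Claisen rearrangement moves the 1,1-dimethylallyl group with allylic inversion from O7 to C6, the only free ortho carbon now that C8 carries the formyl group, and so delivers the linear prenyl group before the dienone tautomerises to the phenol.

**Step 10**
Reactants: 17 7-hydroxy-5-methoxy-3,4-dimethyl-6-(3-methylbut-2-en-1-yl)-2-oxo-2H-chromene-8-carbaldehyde
Product: 18 7-{[tert-butyl(dimethyl)silyl]oxy}-5-methoxy-3,4-dimethyl-6-(3-methylbut-2-en-1-yl)-2-oxo-2H-chromene-8-carbaldehyde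
Conditions: TBSOTf, 2,6-lutidine, CH2Cl2, 0 °C
Reagents that add atoms: tert-butyldimethylsilyl trifluoromethanesulfonate, CC(C)(C)[Si](C)(C)OS(=O)(=O)C(F)(F)F
Why: The reactive silyl triflate silylates the hindered, hydrogen-bonded phenol, so that it cannot quench the organochromium reagent of step 11 and can be freed later together with the other silyl ether.

**Step 11**
Reactants: 9 (5R,6S)-6-[(1S)-1-{[tert-butyl(dimethyl)silyl]oxy}ethyl]-5-methylcyclohex-1-en-1-yl trifluoromethanesulfonate; 18 7-{[tert-butyl(dimethyl)silyl]oxy}-5-methoxy-3,4-dimethyl-6-(3-methylbut-2-en-1-yl)-2-oxo-2H-chromene-8-carbaldehyde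
Product: 19 7-{[tert-butyl(dimethyl)silyl]oxy}-8-{[(5R,6R)-6-[(1S)-1-{[tert-butyl(dimethyl)silyl]oxy}ethyl]-5-methylcyclohex-1-en-1-yl](hydroxy)methyl}-5-methoxy-3,4-dimethyl-6-(3-methylbut-2-en-1-yl)-2H-chromen-2-one (both carbinol epimers)
Conditions: CrCl2 (6 equiv), NiCl2 (2 mol%), DMF, rt
Reagents that add atoms: none
Why: Nozaki–Hiyama–Kishi coupling, in which zerovalent nickel inserts into the alkenyl C–OTf bond and transmetalation gives an alkenyl species of trivalent chromium that adds only to the aldehyde and spares lactone, silyl ethers and alkenes; the new carbinol centre forms without control and is removed in step 12.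

**Step 12**
Reactants: 19 the coupled allylic alcohol (both carbinol epimers)
Product: 20 7-{[tert-butyl(dimethyl)silyl]oxy}-8-{[(5R,6R)-6-[(1S)-1-{[tert-butyl(dimethyl)silyl]oxy}ethyl]-5-methylcyclohex-1-en-1-yl]carbonyl}-5-methoxy-3,4-dimethyl-6-(3-methylbut-2-en-1-yl)-2H-chromen-2-one
Conditions: Dess–Martin periodinane, CH2Cl2, 0 °C to rt
Reagents that add atoms: none
Why: Dess–Martin oxidation converts the allylic and benzylic secondary alcohol into the aryl enone under near-neutral conditions that the prenyl group and both silyl ethers tolerate, and no stereocentre is touched.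

**Step 13**
Reactants: 20 the bis-silylated aryl enone
Product: 21 8-{[(5R,6R)-6-[(1S)-1-hydroxyethyl]-5-methylcyclohex-1-en-1-yl]carbonyl}-7-hydroxy-5-methoxy-3,4-dimethyl-6-(3-methylbut-2-en-1-yl)-2H-chromen-2-one (CNP0197455.1)
Conditions: HF·pyridine, pyridine, THF, 0 °C to rt
Reagents that add atoms: none
Why: Fluoride cleaves the aryl and the secondary alkyl silyl ether in one operation under buffered, weakly acidic conditions, chosen so that the freed phenol should neither add to the enone nor cyclise onto the prenyl group.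

**Compound list**
1 | pentane-2,4-dione (acetylacetone) | CC(=O)CC(C)=O | starting material
2 | (E)-but-2-enal (crotonaldehyde) | C/C=C/C=O | starting material
3 | (3R)-4-acetyl-3-methyl-5-oxohexanal (not isolated) | O=CC[C@@H](C)C(C(C)=O)C(C)=O | intermediate
4 | 1-[(4R)-2-hydroxy-4,6-dimethyl-3,4-dihydro-2H-pyran-5-yl]ethan-1-one (lactol, not isolated) | CC(=O)C1=C(C)OC(O)C[C@H]1C | intermediate
5 | (5R)-6-acetyl-5-methylcyclohex-2-en-1-one (C6 enolisable, undefined) | O=C1C=CC[C@@H](C)C1C(C)=O | intermediate
6 | (5R,6S)-6-[(1S)-1-hydroxyethyl]-5-methylcyclohex-2-en-1-one | O=C1C=CC[C@@H](C)[C@H]1[C@H](C)O | intermediate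
7 | (5R,6S)-6-[(1S)-1-{[tert-butyl(dimethyl)silyl]oxy}ethyl]-5-methylcyclohex-2-en-1-one | O=C1C=CC[C@@H](C)[C@H]1[C@H](C)O[Si](C)(C)C(C)(C)C | intermediate
8 | lithium (5R,6S)-6-[(1S)-1-{[tert-butyl(dimethyl)silyl]oxy}ethyl]-5-methylcyclohex-1-en-1-olate (not isolated) | [Li]OC1=CCC[C@@H](C)[C@H]1[C@H](C)O[Si](C)(C)C(C)(C)C | intermediate
9 | (5R,6S)-6-[(1S)-1-{[tert-butyl(dimethyl)silyl]oxy}ethyl]-5-methylcyclohex-1-en-1-yl trifluoromethanesulfonate | O=S(=O)(OC1=CCC[C@@H](C)[C@H]1[C@H](C)O[Si](C)(C)C(C)(C)C)C(F)(F)F | intermediate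
10 | 5-methoxybenzene-1,3-diol (5-methoxyresorcinol) | COc1cc(O)cc(O)c1 | starting material
11 | ethyl 2-methyl-3-oxobutanoate (ethyl 2-methylacetoacetate) | CCOC(=O)C(C)C(C)=O | starting material
12 | 7-hydroxy-5-methoxy-3,4-dimethyl-2H-chromen-2-one | COc1cc(O)cc2oc(=O)c(C)c(C)c12 | intermediate
13 | 7-hydroxy-5-methoxy-3,4-dimethyl-2-oxo-2H-chromene-8-carbaldehyde | COc1cc(O)c(C=O)c2oc(=O)c(C)c(C)c12 | intermediate
14 | 3-chloro-3-methylbut-1-yne | C#CC(C)(C)Cl | starting material
15 | 5-methoxy-3,4-dimethyl-7-[(2-methylbut-3-yn-2-yl)oxy]-2-oxo-2H-chromene-8-carbaldehyde | COc1cc(OC(C)(C)C#C)c(C=O)c2oc(=O)c(C)c(C)c12 | intermediate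
16 | 5-methoxy-3,4-dimethyl-7-[(2-methylbut-3-en-2-yl)oxy]-2-oxo-2H-chromene-8-carbaldehyde | COc1cc(OC(C)(C)C=C)c(C=O)c2oc(=O)c(C)c(C)c12 | intermediate
17 | 7-hydroxy-5-methoxy-3,4-dimethyl-6-(3-methylbut-2-en-1-yl)-2-oxo-2H-chromene-8-carbaldehyde | COc1c(CC=C(C)C)c(O)c(C=O)c2oc(=O)c(C)c(C)c12 | intermediate
18 | 7-{[tert-butyl(dimethyl)silyl]oxy}-5-methoxy-3,4-dimethyl-6-(3-methylbut-2-en-1-yl)-2-oxo-2H-chromene-8-carbaldehyde | COc1c(CC=C(C)C)c(O[Si](C)(C)C(C)(C)C)c(C=O)c2oc(=O)c(C)c(C)c12 | intermediate
19 | 7-{[tert-butyl(dimethyl)silyl]oxy}-8-{[(5R,6R)-6-[(1S)-1-{[tert-butyl(dimethyl)silyl]oxy}ethyl]-5-methylcyclohex-1-en-1-yl](hydroxy)methyl}-5-methoxy-3,4-dimethyl-6-(3-methylbut-2-en-1-yl)-2H-chromen-2-one (both carbinol epimers) | COc1c(CC=C(C)C)c(O[Si](C)(C)C(C)(C)C)c(C(O)C2=CCC[C@@H](C)[C@H]2[C@H](C)O[Si](C)(C)C(C)(C)C)c2oc(=O)c(C)c(C)c12 | intermediate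
20 | 7-{[tert-butyl(dimethyl)silyl]oxy}-8-{[(5R,6R)-6-[(1S)-1-{[tert-butyl(dimethyl)silyl]oxy}ethyl]-5-methylcyclohex-1-en-1-yl]carbonyl}-5-methoxy-3,4-dimethyl-6-(3-methylbut-2-en-1-yl)-2H-chromen-2-one | COc1c(CC=C(C)C)c(O[Si](C)(C)C(C)(C)C)c(C(=O)C2=CCC[C@@H](C)[C@H]2[C@H](C)O[Si](C)(C)C(C)(C)C)c2oc(=O)c(C)c(C)c12 | intermediate
21 | 8-{[(5R,6R)-6-[(1S)-1-hydroxyethyl]-5-methylcyclohex-1-en-1-yl]carbonyl}-7-hydroxy-5-methoxy-3,4-dimethyl-6-(3-methylbut-2-en-1-yl)-2H-chromen-2-one | COc1c(CC=C(C)C)c(O)c(C(=O)C2=CCC[C@@H](C)[C@H]2[C@H](C)O)c2oc(=O)c(C)c(C)c12 | target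

**Step count**
Total: 13 steps. Longest linear sequence: 9 steps (steps 5–13); the carbocyclic arm is 7 steps (steps 1–4 and 11–13).

**Steps most likely to fail**

Step 2. The reductase may take the wrong C6 epimer of the keto form, or both, so that C6' forms with poor diastereocontrol even though C1'' is set cleanly. The fallback sets out from 5 and returns at 7, and fixes C6' by substrate control instead. A Prelog-selective reductase chosen only for carbonyl-face selectivity would reduce 5 to (5R)-6-[(1S)-1-hydroxyethyl]-5-methylcyclohex-2-en-1-one F1 as a mixture at C6. TBSOTf and 2,6-lutidine would give the silyl ether (5R)-6-[(1S)-1-{[tert-butyl(dimethyl)silyl]oxy}ethyl]-5-methylcyclohex-2-en-1-one F2. LiN(i-Pr)2 in THF at −78 °C would remove the alpha-prime proton at C6 to give the cross-conjugated lithium dienolate lithium (3R)-2-[(1S)-1-{[tert-butyl(dimethyl)silyl]oxy}ethyl]-3-methylcyclohexa-1,5-dien-1-olate F3. A cold quench with 2,6-di-tert-butyl-4-methylphenol should protonate C6 on the face opposite the neighbouring C5 methyl group, which sits pseudoaxial to avoid allylic strain, leaving the side chain cis to that methyl and giving 7.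

Step 1. Dehydration of lactol 4 to a 4H-pyran, or loss of catalyst through enaminone formation with 1, may outrun the aldol closure. The fallback sets out from 2 and returns at 5, and closes the ring by olefination instead of aldol condensation. Commercial 1-(triphenylphosphoranylidene)propan-2-one would be deprotonated at its methyl group (n-BuLi, THF, −78 °C) and acetylated with N-methoxy-N-methylacetamide to 1-(triphenylphosphoranylidene)pentane-2,4-dione F4. Under the same pyrrolidine catalyst F4 should add through C3 to 2 to give (3R)-4-acetyl-3-methyl-5-oxo-6-(triphenylphosphoranylidene)hexanal F5. This closes by intramolecular Wittig reaction between the ylide carbon and the aldehyde to 5. The same two bonds (C6'–C5' and C2'–C3') form, and the ring closure is irreversible.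

Step 11. Oxidative addition and transmetalation may stall, or the alkenylchromium species may be protonated before it adds, because the triflate has a branched neighbour and the aldehyde is flanked on both sides. The fallback sets out from 9 and returns at 19, and uses a more reactive alkenyl metal. Pd(PPh3)4, Me3SnSnMe3 and LiCl in THF at 60 °C would convert 9 into [(5R,6S)-6-[(1S)-1-{[tert-butyl(dimethyl)silyl]oxy}ethyl]-5-methylcyclohex-1-en-1-yl](trimethyl)stannane F6. MeLi in THF at −78 °C would give [(5R,6R)-6-[(1S)-1-{[tert-butyl(dimethyl)silyl]oxy}ethyl]-5-methylcyclohex-1-en-1-yl]lithium F7. F7 would be added to 18 at −78 °C and quenched cold, to forestall migration of the aryl silyl group to the new alkoxide, giving 19.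

**Further compounds**
F1 | step 2 | (5R)-6-[(1S)-1-hydroxyethyl]-5-methylcyclohex-2-en-1-one (C6 epimers) | O=C1C=CC[C@@H](C)C1[C@H](C)O
F2 | step 2 | (5R)-6-[(1S)-1-{[tert-butyl(dimethyl)silyl]oxy}ethyl]-5-methylcyclohex-2-en-1-one (C6 epimers) | O=C1C=CC[C@@H](C)C1[C@H](C)O[Si](C)(C)C(C)(C)C
F3 | step 2 | lithium (3R)-2-[(1S)-1-{[tert-butyl(dimethyl)silyl]oxy}ethyl]-3-methylcyclohexa-1,5-dien-1-olate | [Li]OC1=C([C@H](C)O[Si](C)(C)C(C)(C)C)[C@H](C)CC=C1
F4 | step 1 | 1-(triphenylphosphoranylidene)pentane-2,4-dione | CC(=O)CC(=O)C=P(c1ccccc1)(c1ccccc1)c1ccccc1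
F5 | step 1 | (3R)-4-acetyl-3-methyl-5-oxo-6-(triphenylphosphoranylidene)hexanal | O=CC[C@@H](C)C(C(C)=O)C(=O)C=P(c1ccccc1)(c1ccccc1)c1ccccc1
F6 | step 11 | [(5R,6S)-6-[(1S)-1-{[tert-butyl(dimethyl)silyl]oxy}ethyl]-5-methylcyclohex-1-en-1-yl](trimethyl)stannane | C[Sn](C)(C)C1=CCC[C@@H](C)[C@H]1[C@H](C)O[Si](C)(C)C(C)(C)C
F7 | step 11 | [(5R,6R)-6-[(1S)-1-{[tert-butyl(dimethyl)silyl]oxy}ethyl]-5-methylcyclohex-1-en-1-yl]lithium | [Li]C1=CCC[C@@H](C)[C@H]1[C@H](C)O[Si](C)(C)C(C)(C)C
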